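**Retrosynthetic overview**
1. Selaginellin ⇐ fluoride desilylation and mild-acid dehydration of a fully silylated triaryl carbinol; the cyclohexadienone ring is not built, it is unveiled last from one 4-hydroxyphenyl ring.
2. Biaryl C–C ⇐ Suzuki coupling at the aryl bromide; diarylalkyne C–C ⇐ Sonogashira coupling at the aryl iodide (iodide first).
3. Triaryl carbinol C–C ⇐ aryllithium made by deprotonation between iodine and bromine, added to silyl-protected 4,4'-dihydroxybenzophenone.
4. Benzylic C–O (key bond, first step) ⇐ direct copper-catalysed C–H silyloxylation of the methyl group of 4-bromo-2-iodotoluene, which installs the oxygen already protected.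
5. No ring is constructed: all five six-membered rings come from commercial benzene derivatives.

**Assumptions**
- The target SMILES has no stereocentre, and the two 4-oxyphenyl rings on the central carbon interchange by tautomerism, so there is no configurationally stable stereogenic element and no stereocontrol is needed.
- Bis(tert-butyldimethylsilyl) peroxide is treated as a reagent made beforehand from TBSCl and urea–hydrogen peroxide (by analogy with its trimethylsilyl analogue) and is not counted as a route step.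

**Route**

Step 1
Reactants: 1 4-bromo-2-iodotoluene (4-bromo-2-iodo-1-methylbenzene)
Product: 2 [(4-bromo-2-iodophenyl)methoxy](tert-butyl)dimethylsilane
Conditions: Cu(MeCN)4PF6 (5 mol%), 4,4'-di-tert-butyl-2,2'-bipyridine (6 mol%), (tBuMe2SiO)2 (1.0 equiv), 1 (3.0 equiv, excess recovered by distillation), PhCF3, 50 °C
Reagents that add atoms: bis(tert-butyldimethylsilyl) peroxide, CC(C)(C)[Si](C)(C)OO[Si](C)(C)C(C)(C)C
Why: Proposed new method: copper-catalysed benzylic C–H silyloxylation, in which monovalent copper cleaves the weak O–O bond of the bis-silyl peroxide to a divalent copper silanolate and a silyloxyl radical; this electrophilic oxygen radical abstracts a hydrogen atom from the only weak C–H bond of 1 (the methyl group); the benzyl radical is captured by the divalent copper silanolate and C–O reductive elimination from the trivalent benzylcopper silanolate gives the silyl ether and returns monovalent copper; silyloxyl radicals cannot fragment by beta-scission as tert-butoxyl does, the excess of cheap 1 suppresses a second hydrogen abstraction at the product, and without base at 50 °C copper should not insert into the aryl halides; closest known reaction type: Kharasch–Sosnovsky benzylic/allylic acyloxylation with peresters (also copper radical-relay benzylic C–H etherification); no stereocentre is formed.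

Step 2
Reactants: 3 4,4'-dihydroxybenzophenone
Product: 4 4,4'-bis(tert-butyldimethylsilyloxy)benzophenone
Conditions: TBSCl (2.4 equiv), imidazole (5 equiv), DMF, rt
Reagents that add atoms: tert-butyldimethylsilyl chloride, CC(C)(C)[Si](C)(C)Cl
Why: Imidazole-promoted O-silylation of both phenols (silyl ether protection) gives a non-enolisable ketone without acidic protons whose aryl silyl ethers survive the aryllithium addition and are removed by fluoride at the end; no stereocentre is formed.

Step 3
Reactants: 2 [(4-bromo-2-iodophenyl)methoxy](tert-butyl)dimethylsilane; 4 4,4'-bis(tert-butyldimethylsilyloxy)benzophenone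
Product: 7 [6-bromo-3-({[tert-butyl(dimethyl)silyl]oxy}methyl)-2-iodophenyl]bis(4-{[tert-butyl(dimethyl)silyl]oxy}phenyl)methanol, via aryllithium 5 (not isolated), via lithium alkoxide 6 (not isolated)
Conditions: LiN(iPr)2 (1.1 equiv), THF, −78 °C, 1 h; then 4 (1.05 equiv), −78 °C, 3 h; AcOH, −78 °C to rt
Reagents that add atoms: none
Why: Directed ortho-lithiation followed by 1,2-addition to a ketone: the ring proton flanked by iodine and bromine is by far the most acidic, the lithium amide removes it at −78 °C without halogen–lithium exchange or aryne formation, and the 2,6-dihaloaryllithium adds to the non-enolisable diaryl ketone to give an achiral carbinol (two identical aryl groups, no stereocentre).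

Step 4
Reactants: 7 [6-bromo-3-({[tert-butyl(dimethyl)silyl]oxy}methyl)-2-iodophenyl]bis(4-{[tert-butyl(dimethyl)silyl]oxy}phenyl)methanol; 8 tert-butyl(4-ethynylphenoxy)dimethylsilane
Product: 9 {6-bromo-3-({[tert-butyl(dimethyl)silyl]oxy}methyl)-2-[(4-{[tert-butyl(dimethyl)silyl]oxy}phenyl)ethynyl]phenyl}bis(4-{[tert-butyl(dimethyl)silyl]oxy}phenyl)methanol
Conditions: 8 (1.3 equiv), Pd(PPh3)2Cl2 (5 mol%), CuI (5 mol%), Et3N/THF 1:1, 50 °C
Reagents that add atoms: none
Why: Sonogashira coupling: zerovalent palladium inserts into the C–I bond far faster than into the C–Br bond, so the alkyne is placed between the silyloxymethyl group and the carbinol while the bromide is kept for the next step; no stereocentre is formed.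

Step 5
Reactants: 9 {6-bromo-3-({[tert-butyl(dimethyl)silyl]oxy}methyl)-2-[(4-{[tert-butyl(dimethyl)silyl]oxy}phenyl)ethynyl]phenyl}bis(4-{[tert-butyl(dimethyl)silyl]oxy}phenyl)methanol; 10 (4-{[tert-butyl(dimethyl)silyl]oxy}phenyl)boronic acid
Product: 11 {4'-{[tert-butyl(dimethyl)silyl]oxy}-4-({[tert-butyl(dimethyl)silyl]oxy}methyl)-3-[(4-{[tert-butyl(dimethyl)silyl]oxy}phenyl)ethynyl]biphenyl-2-yl}bis(4-{[tert-butyl(dimethyl)silyl]oxy}phenyl)methanol
Conditions: 10 (1.5 equiv), Pd(OAc)2 (5 mol%), SPhos (10 mol%), K3PO4 (3 equiv), toluene/H2O 10:1, 70 °C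
Reagents that add atoms: none
Why: Suzuki–Miyaura coupling: the remaining aryl bromide, ortho to the carbinol, couples under a bulky electron-rich biarylphosphine catalyst that tolerates ortho substitution, and the mild phosphate base at 70 °C leaves the silyl ethers and the alkyne untouched; no stereocentre is formed.

Step 6
Reactants: 11 {4'-{[tert-butyl(dimethyl)silyl]oxy}-4-({[tert-butyl(dimethyl)silyl]oxy}methyl)-3-[(4-{[tert-butyl(dimethyl)silyl]oxy}phenyl)ethynyl]biphenyl-2-yl}bis(4-{[tert-butyl(dimethyl)silyl]oxy}phenyl)methanol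
Product: 13 selaginellin (4-[{4'-hydroxy-4-(hydroxymethyl)-3-[(4-hydroxyphenyl)ethynyl]biphenyl-2-yl}(4-hydroxyphenyl)methylidene]cyclohexa-2,5-dien-1-one), via desilylated carbinol 12 (not isolated)
Conditions: Bu4NF/AcOH (1:1, 6 equiv), THF, 0 °C to rt; then aqueous AcOH (pH 4), rt
Reagents that add atoms: none
Why: Fluoride-mediated desilylation of the three aryl and one alkyl silyl ether under acetic acid buffering (no free alkoxide next to the alkyne) gives the pentahydroxy carbinol, whose bis(4-hydroxyphenyl)carbinol unit loses water under mild acid to the quinone methide (fuchsone-type dehydration); the product has no stereocentre.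

**Compound list**
1 | 4-bromo-2-iodotoluene | Cc1ccc(Br)cc1I | starting material
2 | [(4-bromo-2-iodophenyl)methoxy](tert-butyl)dimethylsilane | CC(C)(C)[Si](C)(C)OCc1ccc(Br)cc1I | intermediate
3 | 4,4'-dihydroxybenzophenone | O=C(c1ccc(O)cc1)c1ccc(O)cc1 | starting material
4 | 4,4'-bis(tert-butyldimethylsilyloxy)benzophenone | O=C(c1ccc(O[Si](C)(C)C(C)(C)C)cc1)c1ccc(O[Si](C)(C)C(C)(C)C)cc1 | intermediate
5 | [6-bromo-3-({[tert-butyl(dimethyl)silyl]oxy}methyl)-2-iodophenyl]lithium (not isolated) | [Li]c1c(Br)ccc(CO[Si](C)(C)C(C)(C)C)c1I | intermediate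
6 | lithium alkoxide of 7 (not isolated) | [Li]OC(c1ccc(O[Si](C)(C)C(C)(C)C)cc1)(c1ccc(O[Si](C)(C)C(C)(C)C)cc1)c1c(Br)ccc(CO[Si](C)(C)C(C)(C)C)c1I | intermediate
7 | [6-bromo-3-({[tert-butyl(dimethyl)silyl]oxy}methyl)-2-iodophenyl]bis(4-{[tert-butyl(dimethyl)silyl]oxy}phenyl)methanol | OC(c1ccc(O[Si](C)(C)C(C)(C)C)cc1)(c1ccc(O[Si](C)(C)C(C)(C)C)cc1)c1c(Br)ccc(CO[Si](C)(C)C(C)(C)C)c1I | intermediate
8 | tert-butyl(4-ethynylphenoxy)dimethylsilane | C#Cc1ccc(O[Si](C)(C)C(C)(C)C)cc1 | starting material
9 | {6-bromo-3-({[tert-butyl(dimethyl)silyl]oxy}methyl)-2-[(4-{[tert-butyl(dimethyl)silyl]oxy}phenyl)ethynyl]phenyl}bis(4-{[tert-butyl(dimethyl)silyl]oxy}phenyl)methanol | OC(c1ccc(O[Si](C)(C)C(C)(C)C)cc1)(c1ccc(O[Si](C)(C)C(C)(C)C)cc1)c1c(Br)ccc(CO[Si](C)(C)C(C)(C)C)c1C#Cc1ccc(O[Si](C)(C)C(C)(C)C)cc1 | intermediate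
10 | (4-{[tert-butyl(dimethyl)silyl]oxy}phenyl)boronic acid | OB(O)c1ccc(O[Si](C)(C)C(C)(C)C)cc1 | starting material
11 | {4'-{[tert-butyl(dimethyl)silyl]oxy}-4-({[tert-butyl(dimethyl)silyl]oxy}methyl)-3-[(4-{[tert-butyl(dimethyl)silyl]oxy}phenyl)ethynyl]biphenyl-2-yl}bis(4-{[tert-butyl(dimethyl)silyl]oxy}phenyl)methanol | OC(c1ccc(O[Si](C)(C)C(C)(C)C)cc1)(c1ccc(O[Si](C)(C)C(C)(C)C)cc1)c1c(-c2ccc(O[Si](C)(C)C(C)(C)C)cc2)ccc(CO[Si](C)(C)C(C)(C)C)c1C#Cc1ccc(O[Si](C)(C)C(C)(C)C)cc1 | intermediate
12 | {4'-hydroxy-4-(hydroxymethyl)-3-[(4-hydroxyphenyl)ethynyl]biphenyl-2-yl}bis(4-hydroxyphenyl)methanol (not isolated) | OC(c1ccc(O)cc1)(c1ccc(O)cc1)c1c(-c2ccc(O)cc2)ccc(CO)c1C#Cc1ccc(O)cc1 | intermediate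
13 | selaginellin, 4-[{4'-hydroxy-4-(hydroxymethyl)-3-[(4-hydroxyphenyl)ethynyl]biphenyl-2-yl}(4-hydroxyphenyl)methylidene]cyclohexa-2,5-dien-1-one (no stereocentre) | O=C1C=CC(=C(c2ccc(O)cc2)c2c(-c3ccc(O)cc3)ccc(CO)c2C#Cc2ccc(O)cc2)C=C1 | target

**Step count and risks**

Total step count: 6. Longest linear sequence: 5 steps (1 → 2 → 7 → 9 → 11 → 13); step 2 is a one-step side branch.

The three steps most likely to fail:

Step 1 (proposed new C–H silyloxylation). The silyloxyl radical may add to the arene instead of abstracting hydrogen, the product ether may be oxidised further, or copper may not turn over with a silanolate ligand. The fallback uses known chemistry, sets out from 1 and comes back at 2: Wohl–Ziegler bromination of 1 (N-bromosuccinimide, AIBN, PhCF3, 80 °C) gives 4-bromo-1-(bromomethyl)-2-iodobenzene F1; hydrolysis (CaCO3, dioxane/H2O, 100 °C) gives (4-bromo-2-iodophenyl)methanol F2; silylation (TBSCl, imidazole, DMF, rt) gives 2.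

Step 3 (addition of a hindered 2,6-dihaloaryllithium to an electron-rich diaryl ketone). The addition may be too slow at −78 °C, and warming risks aryne formation. The fallback sets out from 2 (through aryllithium 5) and comes back at 7, building the carbinol in two C–C bond formations with the hindered nucleophile meeting an aldehyde instead of a ketone. Aryllithium 5 is trapped at −78 °C with commercial 4-(tert-butyldimethylsilyloxy)benzaldehyde to give the lithium alkoxide F3 and, after NH4Cl work-up, the racemic secondary alcohol [6-bromo-3-({[tert-butyl(dimethyl)silyl]oxy}methyl)-2-iodophenyl](4-{[tert-butyl(dimethyl)silyl]oxy}phenyl)methanol F4. Dess–Martin periodinane (CH2Cl2, rt) oxidises it to the ketone [6-bromo-3-({[tert-butyl(dimethyl)silyl]oxy}methyl)-2-iodophenyl](4-{[tert-butyl(dimethyl)silyl]oxy}phenyl)methanone F5. The unhindered Grignard reagent (4-{[tert-butyl(dimethyl)silyl]oxy}phenyl)magnesium bromide F6, made from commercial (4-bromophenoxy)(tert-butyl)dimethylsilane and Mg in THF, is then added in the presence of LaCl3·2LiCl (THF, −40 to 0 °C) to give the bromomagnesium alkoxide F7, and NH4Cl work-up gives 7.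

Step 4 (Sonogashira coupling at an iodide flanked by the silyloxymethyl group and the triaryl carbinol). Coupling may be slow, the alkyne may homocouple, and copper or divalent palladium may promote 5-exo cyclisation of the tertiary alcohol onto the new alkyne. The fallback sets out from 7 (with 8) and comes back at 9, replacing the copper acetylide/amine manifold by a stoichiometric organozinc (Negishi) coupling. Alkyne 8 is deprotonated with nBuLi (THF, −78 °C) to the lithium acetylide F8 and transmetalated with ZnCl2 to [(4-{[tert-butyl(dimethyl)silyl]oxy}phenyl)ethynyl]zinc chloride F9 (2.2 equiv), which is cross-coupled with 7 using Pd(P(tBu)3)2 (3 mol%) in THF at 40 °C to give 9.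

Further compounds
F1 | step 1 | 4-bromo-1-(bromomethyl)-2-iodobenzene | BrCc1ccc(Br)cc1I
F2 | step 1 | (4-bromo-2-iodophenyl)methanol | OCc1ccc(Br)cc1I
F3 | step 3 | lithium alkoxide of F4 (racemic, not isolated) | [Li]OC(c1ccc(O[Si](C)(C)C(C)(C)C)cc1)c1c(Br)ccc(CO[Si](C)(C)C(C)(C)C)c1I
F4 | step 3 | [6-bromo-3-({[tert-butyl(dimethyl)silyl]oxy}methyl)-2-iodophenyl](4-{[tert-butyl(dimethyl)silyl]oxy}phenyl)methanol (racemic) | OC(c1ccc(O[Si](C)(C)C(C)(C)C)cc1)c1c(Br)ccc(CO[Si](C)(C)C(C)(C)C)c1I
F5 | step 3 | [6-bromo-3-({[tert-butyl(dimethyl)silyl]oxy}methyl)-2-iodophenyl](4-{[tert-butyl(dimethyl)silyl]oxy}phenyl)methanone | O=C(c1ccc(O[Si](C)(C)C(C)(C)C)cc1)c1c(Br)ccc(CO[Si](C)(C)C(C)(C)C)c1I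
F6 | step 3 | (4-{[tert-butyl(dimethyl)silyl]oxy}phenyl)magnesium bromide | Br[Mg]c1ccc(O[Si](C)(C)C(C)(C)C)cc1
F7 | step 3 | bromomagnesium alkoxide of 7 (not isolated) | Br[Mg]OC(c1ccc(O[Si](C)(C)C(C)(C)C)cc1)(c1ccc(O[Si](C)(C)C(C)(C)C)cc1)c1c(Br)ccc(CO[Si](C)(C)C(C)(C)C)c1I
F8 | step 4 | [(4-{[tert-butyl(dimethyl)silyl]oxy}phenyl)ethynyl]lithium (not isolated) | [Li]C#Cc1ccc(O[Si](C)(C)C(C)(C)C)cc1
F9 | step 4 | [(4-{[tert-butyl(dimethyl)silyl]oxy}phenyl)ethynyl]zinc chloride | Cl[Zn]C#Cc1ccc(O[Si](C)(C)C(C)(C)C)cc1
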